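**Plan**

The target is a p-terphenyl with no stereocentre. Its central ring carries benzoates on C1 and C2, free hydroxyls on C4 and C5, and 4-hydroxyphenyl rings on C3 and C6.
Retrosynthesis first removes the two benzoates and goes back, through the central tetrol and its quinone, to 2,5-bis(4-hydroxyphenyl)-3,6-dimethoxy-1,4-benzoquinone.
The two outer rings stand para to each other on C3 and C6, and each has its hydroxyl at C4', para to the biaryl carbon C1'. Each ring is therefore cut at C1'–C2' and C5'–C6' (four bonds in all), leaving an ethynyl group on the quinone and a 1-methoxy-3-silyloxybutadiene.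
The diethynylquinone goes back to bromanil by Stille coupling and methoxide substitution.
Forward: the central ring is bought as a quinone, both outer phenol rings arise together in one twofold cycloaddition with aromatisation, and the central oxygens are then told apart (ketal on one catechol, benzoates on the other). No stereochemistry has to be set.

Key step: step 4

Remark: bromanil, the alkynylstannane and the silyloxydiene are taken as bought. The quinone 5 is assumed to be too sensitive to store and is used at once.

**Route**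

Step 1
Reactants: 1 tetrabromo-1,4-benzoquinone (bromanil)
Product: 2 2,5-dibromo-3,6-dimethoxy-1,4-benzoquinone
Conditions: NaOMe (2.05 equiv), MeOH, 0 °C to rt
Reagents that add atoms: sodium methoxide, C[O-].[Na+]
Why: Methoxide replaces bromide by addition–elimination (vinylogous acyl substitution) on the haloquinone, and the first methoxy group deactivates the carbonyl it is conjugated with so that the second substitution goes to the para-related carbon, the pattern known for chloranil and bromanil with alkoxides.

Step 2
Reactants: 2 2,5-dibromo-3,6-dimethoxy-1,4-benzoquinone; 3 tributyl(trimethylsilylethynyl)stannane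
Product: 4 2,5-dimethoxy-3,6-bis(trimethylsilylethynyl)-1,4-benzoquinone
Conditions: 3 (2.3 equiv), Pd(PPh3)4 (5 mol %), CuI (10 mol %), toluene, 70 °C, Ar
Reagents that add atoms: none
Why: Stille coupling, in which the C–Br bonds of the bromoquinone behave as vinylogous acyl bromides and add zerovalent palladium readily, alkynyl groups transfer from tin fastest of all, and the neutral conditions avoid the amine of a Sonogashira coupling, which would add to the quinone.

Step 3
Reactants: 4 2,5-dimethoxy-3,6-bis(trimethylsilylethynyl)-1,4-benzoquinone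
Product: 5 2,5-diethynyl-3,6-dimethoxy-1,4-benzoquinone
Conditions: Bu4NF (2.2 equiv), AcOH (2.5 equiv), THF, −78 °C; cold aqueous work-up, solution used at once
Reagents that add atoms: none
Why: Fluoride-induced protodesilylation of an alkynylsilane, run cold and buffered with AcOH so that no alkoxide or free fluoride base can add to the alkyne terminus, which becomes electrophilic once the silyl group is gone.

Step 4
Reactants: 5 2,5-diethynyl-3,6-dimethoxy-1,4-benzoquinone; 6 (E)-1-methoxy-3-trimethylsilyloxybuta-1,3-diene
Product: 8 2,5-bis(4-hydroxyphenyl)-3,6-dimethoxy-1,4-benzoquinone (atromentin dimethyl ether), via twofold cycloadduct 7 (not isolated)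
Conditions: 6 (4 equiv), toluene, 25 to 70 °C, Ar, dark; then 1 M HCl, THF, 0 °C to rt
Reagents that add atoms: none
Why: Proposed new method: each ethynyl group of 5 ends an ene-yne-one acceptor (HC≡C–C3=C2–C1=O), so the nucleophilic CH2 end of diene 6 should bond to the terminal alkyne carbon and the methoxy-bearing end to the inner one in a concerted, asynchronous (4+2) cycloaddition that gives the 1,4-cyclohexadiene 7; acid then hydrolyses the silyl enol ether and eliminates methanol to leave the 4-hydroxyphenyl ring. The closest known reaction type is the Diels–Alder reaction of 1-methoxy-3-silyloxybutadienes with acetylenic esters and ketones to give 4-hydroxyaryl carbonyl compounds, whereas an alkynylquinone reacting at its alkyne is not established. Each of the two outer rings is closed in the same way, by an intermolecular (4+2) cycloaddition that forms C1'–C2' and C5'–C6', followed by aromatisation. No stereocentre remains, because the methoxy-bearing carbons of 7 are lost when methanol leaves. The step needs the alkynes to react in preference to the quinone C=C and C=O bonds, which the full substitution of the ring and the vinylogous-ester deactivation by the two methoxy groups should secure, and it needs para regiochemistry, which follows from pairing the diene CH2 terminus with the terminal alkyne carbon.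

Step 5
Reactants: 8 2,5-bis(4-hydroxyphenyl)-3,6-dimethoxy-1,4-benzoquinone
Product: 9 2,5-bis(4-benzyloxyphenyl)-3,6-dimethoxy-1,4-benzoquinone
Conditions: BnBr (2.4 equiv), K2CO3, acetone, 50 °C
Reagents that add atoms: benzyl bromide, BrCc1ccccc1
Why: Williamson ether synthesis on the two phenols, the only acidic groups present, while the tetrasubstituted quinone has no free position for conjugate addition and its vinylogous esters are not displaced by carbonate.

Step 6
Reactants: 9 2,5-bis(4-benzyloxyphenyl)-3,6-dimethoxy-1,4-benzoquinone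
Product: 10 2,5-bis(4-benzyloxyphenyl)-3,6-dihydroxy-1,4-benzoquinone
Conditions: 2 M NaOH, THF/MeOH, 60 °C; then 1 M HCl
Reagents that add atoms: sodium hydroxide, [Na+].[OH-]
Why: Saponification of the two vinylogous methyl esters by addition–elimination of hydroxide, the usual way to 2,5-dihydroxy-3,6-diarylquinones, which leaves aryl benzyl ethers untouched.

Step 7
Reactants: 10 2,5-bis(4-benzyloxyphenyl)-3,6-dihydroxy-1,4-benzoquinone
Product: 11 3,6-bis(4-benzyloxyphenyl)benzene-1,2,4,5-tetrol
Conditions: Na2S2O4, EtOAc/H2O, rt, Ar; carried on without storage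
Reagents that add atoms: none
Why: Dithionite reduction of a quinone to its hydroquinone, which gives the leuco form under mild aqueous conditions that do not touch the benzyl ethers.

Step 8
Reactants: 11 3,6-bis(4-benzyloxyphenyl)benzene-1,2,4,5-tetrol
Product: 12 4,7-bis(4-benzyloxyphenyl)-2,2-diphenyl-1,3-benzodioxole-5,6-diol
Conditions: Ph2CCl2 (1.0 equiv, added slowly), Ph2O, 170 °C, Ar stream
Reagents that add atoms: dichlorodiphenylmethane, ClC(Cl)(c1ccccc1)c1ccccc1
Why: Diphenylmethylene ketal formation from a catechol and a gem-dichloride, in which only two adjacent hydroxyls can close the five-membered ring, and with one equivalent of reagent the mono-ketal should be the main part of a statistical mixture from which unreacted 11 and the bis-ketal (after acid hydrolysis) are returned.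

Step 9
Reactants: 12 4,7-bis(4-benzyloxyphenyl)-2,2-diphenyl-1,3-benzodioxole-5,6-diol
Product: 13 4,7-bis(4-benzyloxyphenyl)-2,2-diphenyl-1,3-benzodioxole-5,6-diyl dibenzoate
Conditions: BzCl (3 equiv), Et3N, DMAP (cat.), CH2Cl2, 0 °C to rt
Reagents that add atoms: benzoyl chloride, O=C(Cl)c1ccccc1
Why: Esterification of the two remaining phenols with an acid chloride under nucleophilic catalysis by DMAP, the ketal and the benzyl ethers being inert.

Step 10
Reactants: 13 4,7-bis(4-benzyloxyphenyl)-2,2-diphenyl-1,3-benzodioxole-5,6-diyl dibenzoate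
Product: 14 3,6-bis(4-hydroxyphenyl)-4,5-dihydroxy-1,2-phenylene dibenzoate (CNP0216579.0)
Conditions: H2 (1 atm), Pd/C (10 wt %), THF/MeOH, rt
Reagents that add atoms: none
Why: Hydrogenolysis over Pd/C cleaves the two benzyl ethers and the benzylic C–O bonds of the diphenylmethylene ketal while aryl benzoates are stable, and no acyl migration can follow because neither benzoate has a free hydroxyl next to it.

**Compound list**

1 | tetrabromo-1,4-benzoquinone (bromanil) | O=C1C(Br)=C(Br)C(=O)C(Br)=C1Br | starting material
2 | 2,5-dibromo-3,6-dimethoxy-1,4-benzoquinone | COC1=C(Br)C(=O)C(OC)=C(Br)C1=O | intermediate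
3 | tributyl(trimethylsilylethynyl)stannane | CCCC[Sn](CCCC)(CCCC)C#C[Si](C)(C)C | starting material
4 | 2,5-dimethoxy-3,6-bis(trimethylsilylethynyl)-1,4-benzoquinone | COC1=C(C#C[Si](C)(C)C)C(=O)C(OC)=C(C#C[Si](C)(C)C)C1=O | intermediate
5 | 2,5-diethynyl-3,6-dimethoxy-1,4-benzoquinone | COC1=C(C#C)C(=O)C(OC)=C(C#C)C1=O | intermediate
6 | (E)-1-methoxy-3-trimethylsilyloxybuta-1,3-diene | CO/C=C/C(=C)O[Si](C)(C)C | starting material
7 | twofold cycloadduct, 2,5-dimethoxy-3,6-bis[6-methoxy-4-(trimethylsilyloxy)cyclohexa-1,4-dien-1-yl]-1,4-benzoquinone (both configurations at each methoxy-bearing carbon) | COC1=C(C2=CCC(O[Si](C)(C)C)=CC2OC)C(=O)C(OC)=C(C2=CCC(O[Si](C)(C)C)=CC2OC)C1=O | intermediate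
8 | 2,5-bis(4-hydroxyphenyl)-3,6-dimethoxy-1,4-benzoquinone (atromentin dimethyl ether) | COC1=C(c2ccc(O)cc2)C(=O)C(OC)=C(c2ccc(O)cc2)C1=O | intermediate
9 | 2,5-bis(4-benzyloxyphenyl)-3,6-dimethoxy-1,4-benzoquinone | COC1=C(c2ccc(OCc3ccccc3)cc2)C(=O)C(OC)=C(c2ccc(OCc3ccccc3)cc2)C1=O | intermediate
10 | 2,5-bis(4-benzyloxyphenyl)-3,6-dihydroxy-1,4-benzoquinone | OC1=C(c2ccc(OCc3ccccc3)cc2)C(=O)C(O)=C(c2ccc(OCc3ccccc3)cc2)C1=O | intermediate
11 | 3,6-bis(4-benzyloxyphenyl)benzene-1,2,4,5-tetrol | Oc1c(O)c(-c2ccc(OCc3ccccc3)cc2)c(O)c(O)c1-c1ccc(OCc2ccccc2)cc1 | intermediate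
12 | 4,7-bis(4-benzyloxyphenyl)-2,2-diphenyl-1,3-benzodioxole-5,6-diol | Oc1c(O)c(-c2ccc(OCc3ccccc3)cc2)c2OC(c3ccccc3)(c3ccccc3)Oc2c1-c1ccc(OCc2ccccc2)cc1 | intermediate
13 | 4,7-bis(4-benzyloxyphenyl)-2,2-diphenyl-1,3-benzodioxole-5,6-diyl dibenzoate | O=C(Oc1c(OC(=O)c2ccccc2)c(-c2ccc(OCc3ccccc3)cc2)c2OC(c3ccccc3)(c3ccccc3)Oc2c1-c1ccc(OCc2ccccc2)cc1)c1ccccc1 | intermediate
14 | 3,6-bis(4-hydroxyphenyl)-4,5-dihydroxy-1,2-phenylene dibenzoate (CNP0216579.0) | O=C(Oc1c(OC(=O)c2ccccc2)c(-c2ccc(O)cc2)c(O)c(O)c1-c1ccc(O)cc1)c1ccccc1 | target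

**Step count and risks**

Total step count: 10. Longest linear sequence: 10 steps (1 to 14).

Steps most likely to fail:

1. Step 4 (new method). The diene may be consumed by electron transfer to the quinone or by addition at the carbonyl groups, and the terminal alkynes may oligomerise before they cycloadd. The fallback uses known chemistry and brings the outer rings in ready-made. Dibromide 2 is coupled twice with 4-benzyloxyphenylboronic acid (Suzuki–Miyaura coupling, PdCl2(dppf), K3PO4, dioxane, 90 °C), a reaction type established for bromoquinones, and this should give 9 directly. The path sets out from 2, comes back at 9 and makes no compound outside the list (F0).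

2. Step 3. Once the silyl groups are off, fluoride, acetate or water may add to the alkyne terminus, fluoride may trigger electron transfer to the quinone, and the product may oligomerise on concentration. The fallback unmasks the alkynes at the arene oxidation level and forms the quinone last. It sets out from 4: Na2S2O4 (EtOAc/H2O) should give 2,5-dimethoxy-3,6-bis(trimethylsilylethynyl)benzene-1,4-diol F1. MeI and K2CO3 in acetone should give 1,2,4,5-tetramethoxy-3,6-bis(trimethylsilylethynyl)benzene F2. K2CO3 in MeOH should then give 1,4-diethynyl-2,3,5,6-tetramethoxybenzene F3, a stable arene whose alkynes are not electrophilic. Oxidative demethylation with (NH4)2Ce(NO3)6 in MeCN/H2O at 0 °C should give 5, where the path comes back to the route just before step 4.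

3. Step 8. Ketalisation may run on to the bis-ketal, the tetrol may be oxidised back to the quinone at 170 °C, and the mono-ketal cannot exceed the statistical share. The fallback differentiates the two halves electronically at the quinone level and sets out from 9.
   - One equivalent of NaOH (THF/H2O, rt) should hydrolyse only one vinylogous ester, because the hydroxyquinone anion resists the second attack, and give 3,6-bis(4-benzyloxyphenyl)-2-hydroxy-5-methoxy-1,4-benzoquinone F4.
   - Na2S2O4 should give 3,6-bis(4-benzyloxyphenyl)-5-methoxybenzene-1,2,4-triol F5.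
   - Its single catechol is ketalised with Ph2CCl2 to 4,7-bis(4-benzyloxyphenyl)-6-methoxy-2,2-diphenyl-1,3-benzodioxol-5-ol F6.
   - The remaining phenol is methylated (MeI, K2CO3, DMF) to 4,7-bis(4-benzyloxyphenyl)-5,6-dimethoxy-2,2-diphenyl-1,3-benzodioxole F7.
   - The ketal is hydrolysed (AcOH/H2O, 90 °C) to 3,6-bis(4-benzyloxyphenyl)-4,5-dimethoxybenzene-1,2-diol F8.
   - Benzoylation (BzCl, Et3N, DMAP) gives 3,6-bis(4-benzyloxyphenyl)-4,5-dimethoxy-1,2-phenylene dibenzoate F9.
   - BBr3 (CH2Cl2, −78 to 0 °C) cleaves the two methyl and two benzyl ethers and should leave the aryl benzoates, so the path comes back at 14.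

**Further compounds**

F0 | step 4 | none | none
F1 | step 3 | 2,5-dimethoxy-3,6-bis(trimethylsilylethynyl)benzene-1,4-diol | COc1c(C#C[Si](C)(C)C)c(O)c(OC)c(C#C[Si](C)(C)C)c1O
F2 | step 3 | 1,2,4,5-tetramethoxy-3,6-bis(trimethylsilylethynyl)benzene | COc1c(OC)c(C#C[Si](C)(C)C)c(OC)c(OC)c1C#C[Si](C)(C)C
F3 | step 3 | 1,4-diethynyl-2,3,5,6-tetramethoxybenzene | COc1c(OC)c(C#C)c(OC)c(OC)c1C#C
F4 | step 8 | 3,6-bis(4-benzyloxyphenyl)-2-hydroxy-5-methoxy-1,4-benzoquinone | COC1=C(c2ccc(OCc3ccccc3)cc2)C(=O)C(O)=C(c2ccc(OCc3ccccc3)cc2)C1=O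
F5 | step 8 | 3,6-bis(4-benzyloxyphenyl)-5-methoxybenzene-1,2,4-triol | COc1c(O)c(-c2ccc(OCc3ccccc3)cc2)c(O)c(O)c1-c1ccc(OCc2ccccc2)cc1
F6 | step 8 | 4,7-bis(4-benzyloxyphenyl)-6-methoxy-2,2-diphenyl-1,3-benzodioxol-5-ol | COc1c(O)c(-c2ccc(OCc3ccccc3)cc2)c2OC(c3ccccc3)(c3ccccc3)Oc2c1-c1ccc(OCc2ccccc2)cc1
F7 | step 8 | 4,7-bis(4-benzyloxyphenyl)-5,6-dimethoxy-2,2-diphenyl-1,3-benzodioxole | COc1c(OC)c(-c2ccc(OCc3ccccc3)cc2)c2OC(c3ccccc3)(c3ccccc3)Oc2c1-c1ccc(OCc2ccccc2)cc1
F8 | step 8 | 3,6-bis(4-benzyloxyphenyl)-4,5-dimethoxybenzene-1,2-diol | COc1c(OC)c(-c2ccc(OCc3ccccc3)cc2)c(O)c(O)c1-c1ccc(OCc2ccccc2)cc1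
F9 | step 8 | 3,6-bis(4-benzyloxyphenyl)-4,5-dimethoxy-1,2-phenylene dibenzoate | COc1c(OC)c(-c2ccc(OCc3ccccc3)cc2)c(OC(=O)c2ccccc2)c(OC(=O)c2ccccc2)c1-c1ccc(OCc2ccccc2)cc1
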